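**Strategy.** Ring B (C5–C10) is traced back to a cyclopentanone: excising C8 together with its methyl leaves the cis-fused hydrindanone 6, whose C9 carbonyl lies between quaternary C10 and methylene C7. In one operation the key step inserts that carbon as diazoethane into the C9–C7 bond, turning the five-membered ring into ring B with the C8 methyl in place. Because C10 carries no hydrogen, the resulting ketone enolises only towards C8, so its enol triflate fixes the C8=C9 double bond. Hydrindanone 6 comes from a radical conjugate addition–enolate alkylation annulation followed by resolution; the dienyl butenolide chain is then built on C9 by cross-couplings.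

Key step: step 5

Remark on numbering: terpenoid numbering is used; ring A = C1–C5 and C10, ring B = C5–C10, C11–C16 = chain carbons from C9 to the butenolide, with CH2OH on C13.

Remark on configuration: the descriptors of the target place the C10 methyl and H-5 on the same face, so the decalin is cis-fused, (4aR,8aS) in the naphthalene numbering (5R,10S in the terpenoid numbering).

Remark on enantiocontrol: no catalytic asymmetric version of the annulation in steps 1 and 2 could be defended, so the absolute configuration is taken by resolution of the racemic ketone 4 (steps 3 and 4).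

**Step 1**
Reactants: 1 2-methylcyclopent-2-en-1-one; 2 5-bromo-2-methylpent-2-ene
Product: 3 3-(5-bromo-2-methylpentan-2-yl)-2-methylcyclopentan-1-one (racemic, both C2 epimers)
Conditions: Fe(acac)3 (30 mol%), PhSiH3, EtOH/ethylene glycol, 60 °C; 1 in excess
Reagents that add atoms: none
Why: Hydrogen atom transfer from the iron hydride to the trisubstituted olefin of 2 gives the tertiary radical, which adds to the unsubstituted β-carbon of enone 1 and is then reduced and protonated at C10 (Mukaiyama-type reductive olefin coupling, Giese addition); C5 forms as a racemate and C10 is still epimerisable, both being settled in steps 2 to 4.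

**Step 2**
Reactants: 3 3-(5-bromo-2-methylpentan-2-yl)-2-methylcyclopentan-1-one
Product: 4 rac-(3aR,7aS)-4,4,7a-trimethyloctahydro-1H-inden-1-one (cis-fused racemate)
Conditions: KOtBu, t-BuOH/THF, 0 °C to rt
Reagents that add atoms: none
Why: Under equilibrating KOtBu the more substituted C10 enolate closes ring A by 6-exo-tet displacement of the primary bromide (intramolecular enolate alkylation), and since the four-atom tether is anchored at C5 it can only reach the enolate face on its own side, so the angular methyl and H-5 end up cis.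

**Step 3**
Reactants: 4 rac-(3aR,7aS)-4,4,7a-trimethyloctahydro-1H-inden-1-one
Product: 5 (1R,3aR,7aS)-4,4,7a-trimethyl-1-{[(S)-N-methyl-S-phenylsulfonimidoyl]methyl}octahydro-1H-inden-1-ol (the diastereomer derived from the (3aR,7aS) ketone)
Conditions: (S)-N,S-dimethyl-S-phenylsulfoximine, n-BuLi, THF, −78 °C; then 4; aq NH4Cl; separation of the two diastereomers on silica
Reagents that add atoms: (S)-N,S-dimethyl-S-phenylsulfoximine, C[S@@](=O)(=NC)c1ccccc1
Why: Sulfoximine resolution of ketones: the lithiated enantiopure sulfoximine should add to the carbonyl from the convex face, cis to the angular methyl, so each enantiomer of 4 gives one diastereomeric β-hydroxy sulfoximine and the two should be separable on silica.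

**Step 4**
Reactants: 5 (1R,3aR,7aS)-4,4,7a-trimethyl-1-{[(S)-N-methyl-S-phenylsulfonimidoyl]methyl}octahydro-1H-inden-1-ol
Product: 6 (3aR,7aS)-4,4,7a-trimethyloctahydro-1H-inden-1-one (single enantiomer)
Conditions: xylenes, 130 °C
Reagents that add atoms: none
Why: β-Hydroxy sulfoximines revert thermally to ketone and sulfoximine (retro-addition), which should release the (3aR,7aS) ketone without touching C5 or C10.

**Step 5**
Reactants: 6 (3aR,7aS)-4,4,7a-trimethyloctahydro-1H-inden-1-one
Product: 7 (4aR,8aS)-2,5,5,8a-tetramethyloctahydronaphthalen-1(2H)-one (both C2 epimers)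
Conditions: CH3CHN2 (toluene solution, from N-ethyl-N-nitrosourea and aq KOH, 0 °C), Sc(OTf)3 (10 mol%), toluene, −78 to 0 °C
Reagents that add atoms: diazoethane, CC=[N+]=[N-]
Why: Sc(OTf)3 activates the C9 carbonyl, the nucleophilic carbon of diazoethane adds to it, and in the resulting alkoxide–diazonium betaine the C7–C9 bond migrates to the new carbon with loss of N2, so that C8 with its methyl is inserted between C9 and C7 and the cyclopentanone of 6 becomes ring B of 7. The closest known reaction type is the Lewis acid catalysed diazoalkane homologation of cycloalkanones, as in the one-carbon enlargement of angular-methyl hydrindanones to the homologous decalones. No ring is closed by cyclisation: ring B arises from the five-membered ring by a 1,2-alkyl shift (five to six atoms). The new stereocentre C8 is not controlled and need not be, since it becomes trigonal in step 6, while C5 and C10 are not involved and keep their configuration. The step needs migration of methylene C7 instead of quaternary C10 and a single insertion; the less substituted carbon migrates preferentially in such homologations, and the product ketone, now flanked by C8–Me and quaternary C10, should be too hindered to take up a second diazoethane.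

**Step 6**
Reactants: 7 (4aR,8aS)-2,5,5,8a-tetramethyloctahydronaphthalen-1(2H)-one
Product: 9 (4aR,8aS)-2,5,5,8a-tetramethyl-3,4,4a,5,6,7,8,8a-octahydronaphthalen-1-yl trifluoromethanesulfonate, via potassium enolate 8 (not isolated)
Conditions: KN(SiMe3)2, THF, −78 to 0 °C; then PhNTf2, −78 °C to rt
Reagents that add atoms: N-phenylbis(trifluoromethanesulfonimide), O=S(=O)(N(c1ccccc1)S(=O)(=O)C(F)(F)F)C(F)(F)F
Why: C10 is quaternary, so the base can deprotonate only C8, and O-triflation of that enolate places the double bond at C8=C9 (regiospecific enol triflate formation), erasing the uncontrolled C8 centre.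

**Step 7**
Reactants: 9 (4aR,8aS)-2,5,5,8a-tetramethyl-3,4,4a,5,6,7,8,8a-octahydronaphthalen-1-yl trifluoromethanesulfonate
Product: 10 (4aR,8aS)-1-ethenyl-2,5,5,8a-tetramethyl-3,4,4a,5,6,7,8,8a-octahydronaphthalene
Conditions: tributyl(vinyl)stannane, Pd(PPh3)4 (5 mol%), LiCl, THF, 65 °C
Reagents that add atoms: tributyl(vinyl)stannane, C=C[Sn](CCCC)(CCCC)CCCC
Why: Stille coupling of the hindered tetrasubstituted enol triflate with the small vinylstannane, with LiCl to assist transmetalation, should install C11 and C12.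

**Step 8**
Reactants: 11 4-{[tert-butyl(dimethyl)silyl]oxy}but-2-yn-1-ol
Product: 13 (2Z)-4-{[tert-butyl(dimethyl)silyl]oxy}-3-iodobut-2-en-1-ol, via cyclic vinylalanate 12 (not isolated)
Conditions: NaAlH2(OCH2CH2OMe)2 (Red-Al), THF, 0 °C to rt; then I2, THF, −78 °C
Reagents that add atoms: iodine, II
Why: The free alkoxide directs trans-hydroalumination so that aluminium sits on the distal alkyne carbon, cis to the CH2O arm in a five-membered alanate, and iodinolysis with retention gives the Z vinyl iodide that fixes the later C13=C14 geometry.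

**Step 9**
Reactants: 10 (4aR,8aS)-1-ethenyl-2,5,5,8a-tetramethyl-3,4,4a,5,6,7,8,8a-octahydronaphthalene; 13 (2Z)-4-{[tert-butyl(dimethyl)silyl]oxy}-3-iodobut-2-en-1-ol
Product: 15 (2E)-3-({[tert-butyl(dimethyl)silyl]oxy}methyl)-5-[(4aR,8aS)-2,5,5,8a-tetramethyl-3,4,4a,5,6,7,8,8a-octahydronaphthalen-1-yl]pent-2-en-1-ol, via alkylborane 14 (not isolated)
Conditions: 9-BBN, THF, 0 °C to rt; then 13, PdCl2(dppf) (5 mol%), AsPh3, Cs2CO3, DMF/H2O, rt
Reagents that add atoms: none
Why: 9-BBN should hydroborate only the terminal vinyl carbon C12 of the diene, and B-alkyl Suzuki–Miyaura coupling with the vinyl iodide proceeds with retention, so C12 ends cis to C15 and the CH2O arm trans, as in the target.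

**Step 10**
Reactants: 15 (2E)-3-({[tert-butyl(dimethyl)silyl]oxy}methyl)-5-[(4aR,8aS)-2,5,5,8a-tetramethyl-3,4,4a,5,6,7,8,8a-octahydronaphthalen-1-yl]pent-2-en-1-ol
Product: 16 (2E)-3-({[tert-butyl(dimethyl)silyl]oxy}methyl)-5-[(4aR,8aS)-2,5,5,8a-tetramethyl-3,4,4a,5,6,7,8,8a-octahydronaphthalen-1-yl]pent-2-enal
Conditions: MnO2, CH2Cl2, rt
Reagents that add atoms: none
Why: MnO2 oxidises the primary allylic alcohol to the enal under neutral conditions that should not isomerise the trisubstituted olefin (allylic oxidation).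

**Step 11**
Reactants: 16 (2E)-3-({[tert-butyl(dimethyl)silyl]oxy}methyl)-5-[(4aR,8aS)-2,5,5,8a-tetramethyl-3,4,4a,5,6,7,8,8a-octahydronaphthalen-1-yl]pent-2-enal
Product: 17 tert-butyl(dimethyl){[(2E,4E)-5-(4,4,5,5-tetramethyl-1,3,2-dioxaborolan-2-yl)-2-{2-[(4aR,8aS)-2,5,5,8a-tetramethyl-3,4,4a,5,6,7,8,8a-octahydronaphthalen-1-yl]ethyl}penta-2,4-dien-1-yl]oxy}silane
Conditions: Cl2CHBpin, CrCl2, LiI, THF, rt
Reagents that add atoms: 2-(dichloromethyl)-4,4,5,5-tetramethyl-1,3,2-dioxaborolane, ClC(Cl)B1OC(C)(C)C(C)(C)O1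
Why: Takai–Utimoto olefination: the gem-dichromium species formed from Cl2CHBpin and CrCl2 adds to the aldehyde and eliminates to the E alkenylboronate, which sets the C15=C16 geometry.

**Step 12**
Reactants: 17 the dienylboronate of step 11; 18 4-bromofuran-2(5H)-one
Product: 19 4-[(1E,3E)-4-({[tert-butyl(dimethyl)silyl]oxy}methyl)-6-[(4aR,8aS)-2,5,5,8a-tetramethyl-3,4,4a,5,6,7,8,8a-octahydronaphthalen-1-yl]hexa-1,3-dien-1-yl]furan-2(5H)-one
Conditions: PdCl2(dppf) (5 mol%), K3PO4, THF/H2O, rt to 40 °C
Reagents that add atoms: none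
Why: Suzuki–Miyaura coupling of the dienylboronate with the activated β-bromo butenolide should form C16–C17 with retention of both olefin geometries under mild base.

**Step 13**
Reactants: 19 the silyl ether of step 12
Product: 20 4-[(1E,3E)-4-(hydroxymethyl)-6-[(4aR,8aS)-2,5,5,8a-tetramethyl-3,4,4a,5,6,7,8,8a-octahydronaphthalen-1-yl]hexa-1,3-dien-1-yl]furan-2(5H)-one (CNP0232848.3)
Conditions: HF·pyridine, THF, 0 °C to rt
Reagents that add atoms: none
Why: Fluoride cleaves the primary silyl ether under buffered, non-basic conditions that should leave the butenolide and the diene untouched (desilylation).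

**Compound list**

1 | 2-methylcyclopent-2-en-1-one | CC1=CCCC1=O | starting material
2 | 5-bromo-2-methylpent-2-ene | CC(C)=CCCBr | starting material
3 | 3-(5-bromo-2-methylpentan-2-yl)-2-methylcyclopentan-1-one (racemic, both C2 epimers) | CC1C(CCC1=O)C(C)(C)CCCBr | intermediate
4 | rac-(3aR,7aS)-4,4,7a-trimethyloctahydro-1H-inden-1-one (cis-fused racemate; the SMILES shows the (3aR,7aS) half) | O=C1[C@@]2(C)CCCC(C)(C)[C@H]2CC1 | intermediate
5 | (1R,3aR,7aS)-4,4,7a-trimethyl-1-{[(S)-N-methyl-S-phenylsulfonimidoyl]methyl}octahydro-1H-inden-1-ol | O[C@@]1(C[S@@](=O)(=NC)c3ccccc3)[C@@]2(C)CCCC(C)(C)[C@H]2CC1 | intermediate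
6 | (3aR,7aS)-4,4,7a-trimethyloctahydro-1H-inden-1-one (single enantiomer) | O=C1[C@@]2(C)CCCC(C)(C)[C@H]2CC1 | intermediate
7 | (4aR,8aS)-2,5,5,8a-tetramethyloctahydronaphthalen-1(2H)-one (both C2 epimers) | CC1C(=O)[C@@]2(C)CCCC(C)(C)[C@H]2CC1 | intermediate
8 | potassium (4aR,8aS)-2,5,5,8a-tetramethyl-3,4,4a,5,6,7,8,8a-octahydronaphthalen-1-olate | CC1=C([O-])[C@@]2(C)CCCC(C)(C)[C@H]2CC1.[K+] | intermediate (not isolated)
9 | (4aR,8aS)-2,5,5,8a-tetramethyl-3,4,4a,5,6,7,8,8a-octahydronaphthalen-1-yl trifluoromethanesulfonate | CC1=C(OS(=O)(=O)C(F)(F)F)[C@@]2(C)CCCC(C)(C)[C@H]2CC1 | intermediate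
10 | (4aR,8aS)-1-ethenyl-2,5,5,8a-tetramethyl-3,4,4a,5,6,7,8,8a-octahydronaphthalene | CC1=C(C=C)[C@@]2(C)CCCC(C)(C)[C@H]2CC1 | intermediate
11 | 4-{[tert-butyl(dimethyl)silyl]oxy}but-2-yn-1-ol | OCC#CCO[Si](C)(C)C(C)(C)C | starting material
12 | sodium cyclic vinylalanate from trans-hydroalumination of 11 (five-membered O–Al–C=C–C ring, two 2-methoxyethoxy groups on aluminium) | COCCO[Al-]1(OCCOC)OCC=C1CO[Si](C)(C)C(C)(C)C.[Na+] | intermediate (not isolated)
13 | (2Z)-4-{[tert-butyl(dimethyl)silyl]oxy}-3-iodobut-2-en-1-ol | OC/C=C(\I)CO[Si](C)(C)C(C)(C)C | intermediate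
14 | 9-{2-[(4aR,8aS)-2,5,5,8a-tetramethyl-3,4,4a,5,6,7,8,8a-octahydronaphthalen-1-yl]ethyl}-9-borabicyclo[3.3.1]nonane | CC1=C(CCB3C4CCCC3CCC4)[C@@]2(C)CCCC(C)(C)[C@H]2CC1 | intermediate (not isolated)
15 | (2E)-3-({[tert-butyl(dimethyl)silyl]oxy}methyl)-5-[(4aR,8aS)-2,5,5,8a-tetramethyl-3,4,4a,5,6,7,8,8a-octahydronaphthalen-1-yl]pent-2-en-1-ol | CC1=C(CC/C(=C\CO)CO[Si](C)(C)C(C)(C)C)[C@@]2(C)CCCC(C)(C)[C@H]2CC1 | intermediate
16 | (2E)-3-({[tert-butyl(dimethyl)silyl]oxy}methyl)-5-[(4aR,8aS)-2,5,5,8a-tetramethyl-3,4,4a,5,6,7,8,8a-octahydronaphthalen-1-yl]pent-2-enal | CC1=C(CC/C(=C\C=O)CO[Si](C)(C)C(C)(C)C)[C@@]2(C)CCCC(C)(C)[C@H]2CC1 | intermediate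
17 | tert-butyl(dimethyl){[(2E,4E)-5-(4,4,5,5-tetramethyl-1,3,2-dioxaborolan-2-yl)-2-{2-[(4aR,8aS)-2,5,5,8a-tetramethyl-3,4,4a,5,6,7,8,8a-octahydronaphthalen-1-yl]ethyl}penta-2,4-dien-1-yl]oxy}silane | CC1=C(CC/C(=C\C=C\B3OC(C)(C)C(C)(C)O3)CO[Si](C)(C)C(C)(C)C)[C@@]2(C)CCCC(C)(C)[C@H]2CC1 | intermediate
18 | 4-bromofuran-2(5H)-one | BrC1=CC(=O)OC1 | starting material
19 | 4-[(1E,3E)-4-({[tert-butyl(dimethyl)silyl]oxy}methyl)-6-[(4aR,8aS)-2,5,5,8a-tetramethyl-3,4,4a,5,6,7,8,8a-octahydronaphthalen-1-yl]hexa-1,3-dien-1-yl]furan-2(5H)-one | CC1=C(CC/C(=C\C=C\C3=CC(=O)OC3)CO[Si](C)(C)C(C)(C)C)[C@@]2(C)CCCC(C)(C)[C@H]2CC1 | intermediate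
20 | 4-[(1E,3E)-4-(hydroxymethyl)-6-[(4aR,8aS)-2,5,5,8a-tetramethyl-3,4,4a,5,6,7,8,8a-octahydronaphthalen-1-yl]hexa-1,3-dien-1-yl]furan-2(5H)-one (CNP0232848.3) | CC1=C(CC/C(=C\C=C\C3=CC(=O)OC3)CO)[C@@]2(C)CCCC(C)(C)[C@H]2CC1 | target

**Step count.** Total: 13 steps. Longest linear sequence: 12 steps (steps 1–7 and 9–13; step 8 makes the side-chain fragment).

**Steps most likely to fail**

1. Step 5 (key step). The quaternary C10 may migrate in competition with C7, a second carbon may insert into 7, or the hindered carbonyl may give an oxirane. The fallback sets out from 6 and comes back at 7; it enlarges the ring by a cyclopropanol fragmentation whose regiochemistry is fixed by the enol ether. LiN(i-Pr)2 and Me3SiCl can only give the C7–C9 silyl enol ether trimethyl{[(3aR,7aS)-4,4,7a-trimethyl-3a,4,5,6,7,7a-hexahydro-3H-inden-1-yl]oxy}silane F1. Et2Zn and 1,1-diiodoethane (Simmons–Smith type ethylidene transfer) should convert it into the siloxy methylcyclopropane fused across C7–C9 F2. FeCl3 in DMF should cleave the internal C7–C9 bond of this cyclopropanol derivative (β-keto radical, chlorine transfer), and NaOAc then eliminates HCl to the ring-enlarged enone (4aR,8aS)-2,5,5,8a-tetramethyl-4a,5,6,7,8,8a-hexahydronaphthalen-1(4H)-one F3. Hydrogenation (H2, Pd/C, EtOAc) saturates C7=C8 and returns to 7.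

2. Step 1. Radical addition to the α-substituted enone may be slow, so that reduction or isomerisation of the olefin takes over, or the primary bromide may be lost. The fallback sets out from 1 and comes back at 3; it generates the same tertiary radical from a redox-active ester. Commercial 5-bromo-2,2-dimethylpentanoic acid with N-hydroxyphthalimide, N,N'-diisopropylcarbodiimide and DMAP should give 1,3-dioxoisoindolin-2-yl 5-bromo-2,2-dimethylpentanoate F4. Under Ru(bpy)3(PF6)2, Hantzsch ester, i-Pr2NEt and blue light in CH2Cl2 this ester should lose CO2, and the radical adds to 1 to give 3.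

3. Step 3. The sulfoximine may add with poor facial selectivity, or the diastereomers may not separate, so that the enantiomers of 4 are not parted. The fallback sets out from 4 and comes back at 6. Corey–Bakshi–Shibata reduction (BH3·SMe2, (S)-2-methyl-CBS-oxazaborolidine, THF) should, under reagent control, give 1R carbinols from both enantiomers of 4, that is two diastereomers. The one with OH trans to the angular methyl, (1R,3aR,7aS)-4,4,7a-trimethyloctahydro-1H-inden-1-ol F5, is separated on silica and oxidised with Dess–Martin periodinane to 6.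

**Further compounds**

F1 | step 5 | trimethyl{[(3aR,7aS)-4,4,7a-trimethyl-3a,4,5,6,7,7a-hexahydro-3H-inden-1-yl]oxy}silane | C[Si](C)(C)OC=1[C@@]2(C)CCCC(C)(C)[C@H]2CC=1
F2 | step 5 | siloxy methylcyclopropane from F1 (CH–CH3 bridging C7 and C9 of the hydrindane, OSiMe3 on C9; mixture of cyclopropane stereoisomers) | C[Si](C)(C)OC13[C@@]2(C)CCCC(C)(C)[C@H]2CC1C3C
F3 | step 5 | (4aR,8aS)-2,5,5,8a-tetramethyl-4a,5,6,7,8,8a-hexahydronaphthalen-1(4H)-one | CC=1C(=O)[C@@]2(C)CCCC(C)(C)[C@H]2CC=1
F4 | step 1 | 1,3-dioxoisoindolin-2-yl 5-bromo-2,2-dimethylpentanoate | O=C(ON1C(=O)c2ccccc2C1=O)C(C)(C)CCCBr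
F5 | step 3 | (1R,3aR,7aS)-4,4,7a-trimethyloctahydro-1H-inden-1-ol | O[C@H]1[C@@]2(C)CCCC(C)(C)[C@H]2CC1
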